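**Retrosynthetic overview** (labdane numbering: ring A = C1–C5, C10; ring B = C5–C10; C17 = carboxyl carbon; C20 = angular methyl)

1. The C17 carboxyl is cut back to a C8 ketone (Δ7 enol triflate, hydroxycarbonylation); the isobutyrate is put on C15–OH last.
2. The C9–C11 bond comes from addition of a side-chain alkyllithium to a C9 carbonyl, followed by removal of the C9 oxygen with SmI2 (alkylative 1,2-carbonyl transposition C9 → C8); C9 is set under thermodynamic control.
3. Ring A is cut at C1–C10 and C2–C3: both bonds come from one Michael/Wittig annulation of a ring-B enol silane–aldehyde with vinyltriphenylphosphonium bromide (the C1–C2 unit); the C2=C3 olefin is then hydrogenated.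
4. Enabling feature: C10 is the α-carbon of a ring-B ketone (C9), and C3 sits 1,5 to that carbonyl across the quaternary gem-dimethyl carbon C4 (C9–C10–C5–C4–C3). C10 can therefore be an enolate carbon and C3 a non-enolizable aldehyde, and the C5 stereocenter next to C10 steers the new quaternary center.
5. Ring order: ring B is bought as 2-methylcyclohex-2-en-1-one (C5, C4 and C3 come from an asymmetric Mukaiyama–Michael addition); ring A is closed second, in the key step.

Key step: step 3

Assumption: the enantiomer of the oxazaborolidinium catalyst in step 1 is chosen so that the (R)-adduct 3 is formed.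

**Step 1**
Reactants: 1 2-methylcyclohex-2-en-1-one; 2 [(1-methoxy-2-methylprop-1-en-1-yl)oxy]trimethylsilane
Product: 3 methyl 2-methyl-2-[(1R)-2-methyl-3-[(trimethylsilyl)oxy]cyclohex-2-en-1-yl]propanoate
Conditions: 2 (1.3 equiv), 3,3-diphenyl-1-(o-tolyl)tetrahydro-1H,3H-pyrrolo[1,2-c][1,3,2]oxazaborole·HNTf2 (20 mol%, the enantiomer that delivers 3), Ph3PO (25 mol%), toluene, −20 °C
Reagents that add atoms: none
Why: In this catalytic enantioselective Mukaiyama–Michael addition the cationic chiral boron Lewis acid binds the enone carbonyl and shields one face of the β-carbon, so that the ketene acetal should set the C5 stereocenter, while Ph3PO relays the silyl group to the enolate oxygen and the tetrasubstituted enol silane is obtained regiospecifically.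

**Step 2**
Reactants: 3 methyl 2-methyl-2-[(1R)-2-methyl-3-[(trimethylsilyl)oxy]cyclohex-2-en-1-yl]propanoate
Product: 4 2-methyl-2-[(1R)-2-methyl-3-[(trimethylsilyl)oxy]cyclohex-2-en-1-yl]propanal
Conditions: i-Bu2AlH (1.2 equiv), CH2Cl2, −78 °C; then MeOH, aq. potassium sodium tartrate
Reagents that add atoms: none
Why: In this partial ester reduction the tetrahedral aluminate of the hindered α-quaternary ester should persist at −78 °C and collapse to the aldehyde only on work-up, the enol silane is inert to the hydride, and no stereocenter is touched.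

**Step 3**
Reactants: 4 2-methyl-2-[(1R)-2-methyl-3-[(trimethylsilyl)oxy]cyclohex-2-en-1-yl]propanal; 5 triphenyl(vinyl)phosphonium bromide
Product: 8 (4aS,8aS)-5,5,8a-trimethyl-3,4,4a,5,8,8a-hexahydronaphthalen-1(2H)-one, via sulfonium enolate 6 (not isolated), via phosphorus ylide 7 (not isolated)
Conditions: 5 (1.3 equiv), tris(dimethylamino)sulfonium difluorotrimethylsilicate (TASF, 1.1 equiv, slow addition), THF/MeCN, 4 Å molecular sieves, −40 °C → rt, then 50 °C
Reagents that add atoms: none
Why: Fluoride cleaves the O–Si bond of 4 and frees the tetrasubstituted enolate 6 regiospecifically and without a proton source, so that it cannot equilibrate to the other α-carbon; 6 adds in a Michael reaction to the terminal carbon of the vinylphosphonium salt (new C1–C10 bond) to give the non-stabilized ylide 7, which closes on the aldehyde in an intramolecular Wittig reaction (new C2=C3 bond, loss of Ph3PO). The closest known reaction type is the tandem Michael addition/intramolecular Wittig annulation of keto- and aldehydo-enolates with vinyltriphenylphosphonium bromide, here combined with the fluoride generation of naked enolates from enol silanes. Ring A is closed by attack of the ylide carbon on the carbonyl carbon three atoms away from C10 (six-membered ring, exo mode at the C=O, via the oxaphosphetane), which can only give the cis ring olefin. The new quaternary stereocenter C10 is controlled by C5: A(1,2) strain with the C10 methyl forces the C(CH3)2CHO group pseudoaxial and the acceptor should attack the enolate face anti to it, so that C1 and C4 end up trans and the ring fusion trans. The step needs C- over O-alkylation and a Michael addition faster than aldol chemistry; the soft, unhindered, cationic acceptor favors C-attack, the aldehyde has no α-hydrogen and is neopentylic, its addition to the enolate oxygen (lactolate) is reversible, and the aldol at C10 would give a four-membered ring.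

**Step 4**
Reactants: 8 (4aS,8aS)-5,5,8a-trimethyl-3,4,4a,5,8,8a-hexahydronaphthalen-1(2H)-one
Product: 9 (4aS,8aS)-5,5,8a-trimethyloctahydronaphthalen-1(2H)-one
Conditions: H2 (1 atm), 10% Pd/C, EtOAc, rt
Reagents that add atoms: none
Why: Heterogeneous catalytic hydrogenation should saturate the cis-disubstituted ring-A olefin, the only C=C bond present, and leave the hindered ketone and both stereocenters untouched.

**Step 5**
Reactants: 9 (4aS,8aS)-5,5,8a-trimethyloctahydronaphthalen-1(2H)-one
Product: 10 (4aS,8aS)-2-hydroxy-5,5,8a-trimethyl-4a,5,6,7,8,8a-hexahydronaphthalen-1(4H)-one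
Conditions: O2 (1 atm), KOtBu (3 equiv), t-BuOH, rt; then aq. HCl
Reagents that add atoms: dioxygen, O=O
Why: In this base-mediated autoxidation of a ketone flanked by a quaternary carbon, the only possible enolate (toward C8) should trap O2 and the α-hydroperoxide lose water to the 1,2-dione, which rests as the diosphenol enolized toward C7 because C10 carries no hydrogen.

**Step 6**
Reactants: 10 (4aS,8aS)-2-hydroxy-5,5,8a-trimethyl-4a,5,6,7,8,8a-hexahydronaphthalen-1(4H)-one
Product: 11 (4aS,8aS)-5,5,8a-trimethyl-2-[(triethylsilyl)oxy]-4a,5,6,7,8,8a-hexahydronaphthalen-1(4H)-one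
Conditions: Et3SiCl, imidazole, DMF, 0 °C → rt
Reagents that add atoms: chlorotriethylsilane, CC[Si](Cl)(CC)CC
Why: O-Silylation of the acidic enol hydroxyl (silyl ether formation) masks C8 at the ketone oxidation level and leaves the C9 carbonyl as the only electrophilic site.

**Step 7**
Reactants: 12 (2E)-3-methylpent-2-en-4-yn-1-ol
Product: 13 tert-butyl{[(2E)-3-methylpent-2-en-4-yn-1-yl]oxy}diphenylsilane
Conditions: t-BuPh2SiCl, imidazole, CH2Cl2, rt
Reagents that add atoms: tert-butyl(chloro)diphenylsilane, CC(C)(C)[Si](Cl)(c1ccccc1)c1ccccc1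
Why: Silyl ether formation protects the primary allylic alcohol with a group that should survive the alkyllithium, dilute HCl, SmI2 and the palladium step.

**Step 8**
Reactants: 13 tert-butyl{[(2E)-3-methylpent-2-en-4-yn-1-yl]oxy}diphenylsilane
Product: 14 tert-butyl{[(2E)-3-methylpenta-2,4-dien-1-yl]oxy}diphenylsilane
Conditions: H2 (1 atm), Pd/CaCO3 poisoned with Pb(OAc)2, quinoline, hexane/EtOAc, rt
Reagents that add atoms: none
Why: Semihydrogenation of the terminal alkyne on the poisoned palladium surface (Lindlar reduction) should stop at the vinyl group and leave the trisubstituted E-olefin, whose geometry comes from 12, unchanged.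

**Step 9**
Reactants: 14 tert-butyl{[(2E)-3-methylpenta-2,4-dien-1-yl]oxy}diphenylsilane
Product: 16 tert-butyl{[(2E)-5-iodo-3-methylpent-2-en-1-yl]oxy}diphenylsilane, via alkylborane 15 (not isolated)
Conditions: 9-BBN (1.1 equiv), THF, 0 °C → rt; then I2, NaOMe, MeOH, 0 °C
Reagents that add atoms: iodine, [I][I]
Why: Anti-Markovnikov hydroboration with the bulky 9-BBN should take place only at the monosubstituted terminus of the diene, and base-promoted iodinolysis of the primary B-alkyl bond then gives the homoallylic iodide.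

**Step 10**
Reactants: 16 tert-butyl{[(2E)-5-iodo-3-methylpent-2-en-1-yl]oxy}diphenylsilane; 11 (4aS,8aS)-5,5,8a-trimethyl-2-[(triethylsilyl)oxy]-4a,5,6,7,8,8a-hexahydronaphthalen-1(4H)-one
Product: 19 (1R,4aS,8aS)-1-[(3E)-5-{[tert-butyl(diphenyl)silyl]oxy}-3-methylpent-3-en-1-yl]-1-hydroxy-5,5,8a-trimethyloctahydronaphthalen-2(1H)-one, via alkyllithium 17 (not isolated), via tertiary carbinol 18 (not isolated)
Conditions: 16 (1.3 equiv), t-BuLi (2.6 equiv), Et2O, −78 °C; then 11, THF, −78 → −20 °C; then 1 M HCl, THF, 0 °C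
Reagents that add atoms: none
Why: Iodine–lithium exchange followed by 1,2-addition of the primary alkyllithium to the only carbonyl of the α-silyloxy enone (no α-hydrogen is available for enolization) should occur from the face anti to the axial C10 methyl, and mild acid hydrolysis of the silyl enol ether unveils the C8 ketone; the C9 configuration formed here is reset in step 11.

**Step 11**
Reactants: 19 (1R,4aS,8aS)-1-[(3E)-5-{[tert-butyl(diphenyl)silyl]oxy}-3-methylpent-3-en-1-yl]-1-hydroxy-5,5,8a-trimethyloctahydronaphthalen-2(1H)-one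
Product: 20 (1R,4aS,8aS)-1-[(3E)-5-{[tert-butyl(diphenyl)silyl]oxy}-3-methylpent-3-en-1-yl]-5,5,8a-trimethyloctahydronaphthalen-2(1H)-one
Conditions: SmI2 (2.5 equiv), THF/MeOH, −78 °C → rt; then K2CO3 (cat.), MeOH, rt
Reagents that add atoms: none
Why: Reductive cleavage of the α-hydroxy ketone by SmI2 (two single-electron transfers, loss of the C9 oxygen as hydroxide) gives the samarium enolate, and its protonation and base equilibration α to the ketone should place the side chain equatorial (9β) with H-9 on the face anti to the C10 methyl, which is the thermodynamically favored arrangement.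

**Step 12**
Reactants: 20 (1R,4aS,8aS)-1-[(3E)-5-{[tert-butyl(diphenyl)silyl]oxy}-3-methylpent-3-en-1-yl]-5,5,8a-trimethyloctahydronaphthalen-2(1H)-one
Product: 21 (1R,4aS,8aS)-1-[(3E)-5-{[tert-butyl(diphenyl)silyl]oxy}-3-methylpent-3-en-1-yl]-5,5,8a-trimethyl-1,4,4a,5,6,7,8,8a-octahydronaphthalen-2-yl trifluoromethanesulfonate
Conditions: KN(SiMe3)2 (1.1 equiv), THF, −78 °C; then PhNTf2, −78 → 0 °C; aq. NH4Cl
Reagents that add atoms: N-phenylbis(trifluoromethanesulfonimide), O=S(=O)(N(c1ccccc1)S(=O)(=O)C(F)(F)F)C(F)(F)F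
Why: Kinetic deprotonation by the bulky amide should occur at the unhindered C7 methylene and not at the tertiary C9–H next to the quaternary C10, so that O-triflation of the enolate gives the Δ7 enol triflate without epimerizing C9.

**Step 13**
Reactants: 21 (1R,4aS,8aS)-1-[(3E)-5-{[tert-butyl(diphenyl)silyl]oxy}-3-methylpent-3-en-1-yl]-5,5,8a-trimethyl-1,4,4a,5,6,7,8,8a-octahydronaphthalen-2-yl trifluoromethanesulfonate
Product: 22 (1R,4aS,8aS)-1-[(3E)-5-{[tert-butyl(diphenyl)silyl]oxy}-3-methylpent-3-en-1-yl]-5,5,8a-trimethyl-1,4,4a,5,6,7,8,8a-octahydronaphthalene-2-carboxylic acid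
Conditions: Pd(OAc)2 (5 mol%), PPh3 (10 mol%), CO (1 atm), KOAc (4 equiv), DMF/H2O, rt → 50 °C; then aq. HCl
Reagents that add atoms: carbon monoxide, [C-]#[O+]; water, O
Why: In this palladium-catalyzed hydroxycarbonylation of an enol triflate, oxidative addition to zerovalent palladium, CO insertion and hydrolysis of the acylpalladium should give the α,β-unsaturated acid with the double bond fixed at C7=C8, and the allylic silyl ether is not ionized.

**Step 14**
Reactants: 22 (1R,4aS,8aS)-1-[(3E)-5-{[tert-butyl(diphenyl)silyl]oxy}-3-methylpent-3-en-1-yl]-5,5,8a-trimethyl-1,4,4a,5,6,7,8,8a-octahydronaphthalene-2-carboxylic acid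
Product: 23 (1R,4aS,8aS)-1-[(3E)-5-hydroxy-3-methylpent-3-en-1-yl]-5,5,8a-trimethyl-1,4,4a,5,6,7,8,8a-octahydronaphthalene-2-carboxylic acid
Conditions: Bu4NF (3 equiv), THF, 0 °C → rt; then aq. NH4Cl
Reagents that add atoms: none
Why: Fluoride-mediated desilylation should free the primary allylic alcohol, while the carboxylate formed under the basic conditions is inert.

**Step 15**
Reactants: 23 (1R,4aS,8aS)-1-[(3E)-5-hydroxy-3-methylpent-3-en-1-yl]-5,5,8a-trimethyl-1,4,4a,5,6,7,8,8a-octahydronaphthalene-2-carboxylic acid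
Product: 25 (1R,4aS,8aS)-5,5,8a-trimethyl-1-[(3E)-3-methyl-5-[(2-methylpropanoyl)oxy]pent-3-en-1-yl]-1,4,4a,5,6,7,8,8a-octahydronaphthalene-2-carboxylic acid, via mixed anhydride 24 (not isolated)
Conditions: (i-PrCO)2O (3 equiv), pyridine, DMAP (10 mol%), CH2Cl2, 0 °C → rt; then THF/H2O/pyridine, rt
Reagents that add atoms: 2-methylpropanoic anhydride, CC(C)C(=O)OC(=O)C(C)C
Why: DMAP-catalyzed acyl transfer esterifies the primary allylic alcohol and at the same time converts the carboxyl group into the mixed anhydride 24, which should be hydrolyzed selectively in the aqueous pyridine stage while the isobutyrate ester survives.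

**Compound list**

1 | 2-methylcyclohex-2-en-1-one | CC1=CCCCC1=O | starting material
2 | [(1-methoxy-2-methylprop-1-en-1-yl)oxy]trimethylsilane | COC(O[Si](C)(C)C)=C(C)C | starting material
3 | methyl 2-methyl-2-[(1R)-2-methyl-3-[(trimethylsilyl)oxy]cyclohex-2-en-1-yl]propanoate | COC(=O)C(C)(C)[C@@H]1CCCC(O[Si](C)(C)C)=C1C | intermediate
4 | 2-methyl-2-[(1R)-2-methyl-3-[(trimethylsilyl)oxy]cyclohex-2-en-1-yl]propanal | O=CC(C)(C)[C@@H]1CCCC(O[Si](C)(C)C)=C1C | intermediate
5 | triphenyl(vinyl)phosphonium bromide | C=C[P+](c1ccccc1)(c1ccccc1)c1ccccc1.[Br-] | starting material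
6 | tris(dimethylamino)sulfonium (3R)-2-methyl-3-(2-methyl-1-oxopropan-2-yl)cyclohex-1-en-1-olate | O=CC(C)(C)[C@@H]1CCCC([O-])=C1C.CN(C)[S+](N(C)C)N(C)C | intermediate
7 | 2-methyl-2-{(1S,2S)-2-methyl-3-oxo-2-[2-(triphenyl-λ5-phosphanylidene)ethyl]cyclohexyl}propanal | O=CC(C)(C)[C@@H]1CCCC(=O)[C@@]1(C)CC=P(c1ccccc1)(c1ccccc1)c1ccccc1 | intermediate
8 | (4aS,8aS)-5,5,8a-trimethyl-3,4,4a,5,8,8a-hexahydronaphthalen-1(2H)-one | O=C1CCC[C@H]2C(C)(C)C=CC[C@]12C | intermediate
9 | (4aS,8aS)-5,5,8a-trimethyloctahydronaphthalen-1(2H)-one | O=C1CCC[C@H]2C(C)(C)CCC[C@]12C | intermediate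
10 | (4aS,8aS)-2-hydroxy-5,5,8a-trimethyl-4a,5,6,7,8,8a-hexahydronaphthalen-1(4H)-one | O=C1C(O)=CC[C@H]2C(C)(C)CCC[C@]12C | intermediate
11 | (4aS,8aS)-5,5,8a-trimethyl-2-[(triethylsilyl)oxy]-4a,5,6,7,8,8a-hexahydronaphthalen-1(4H)-one | O=C1C(O[Si](CC)(CC)CC)=CC[C@H]2C(C)(C)CCC[C@]12C | intermediate
12 | (2E)-3-methylpent-2-en-4-yn-1-ol | C/C(=C\CO)C#C | starting material
13 | tert-butyl{[(2E)-3-methylpent-2-en-4-yn-1-yl]oxy}diphenylsilane | C/C(=C\CO[Si](c1ccccc1)(c1ccccc1)C(C)(C)C)C#C | intermediate
14 | tert-butyl{[(2E)-3-methylpenta-2,4-dien-1-yl]oxy}diphenylsilane | C/C(=C\CO[Si](c1ccccc1)(c1ccccc1)C(C)(C)C)C=C | intermediate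
15 | 9-[(3E)-5-{[tert-butyl(diphenyl)silyl]oxy}-3-methylpent-3-en-1-yl]-9-borabicyclo[3.3.1]nonane | C/C(=C\CO[Si](c1ccccc1)(c1ccccc1)C(C)(C)C)CCB1C2CCCC1CCC2 | intermediate
16 | tert-butyl{[(2E)-5-iodo-3-methylpent-2-en-1-yl]oxy}diphenylsilane | C/C(=C\CO[Si](c1ccccc1)(c1ccccc1)C(C)(C)C)CCI | intermediate
17 | [(3E)-5-{[tert-butyl(diphenyl)silyl]oxy}-3-methylpent-3-en-1-yl]lithium | C/C(=C\CO[Si](c1ccccc1)(c1ccccc1)C(C)(C)C)CC[Li] | intermediate
18 | (1R,4aS,8aS)-1-[(3E)-5-{[tert-butyl(diphenyl)silyl]oxy}-3-methylpent-3-en-1-yl]-5,5,8a-trimethyl-2-[(triethylsilyl)oxy]-1,4,4a,5,6,7,8,8a-octahydronaphthalen-1-ol | C/C(=C\CO[Si](c1ccccc1)(c1ccccc1)C(C)(C)C)CC[C@]1(O)C(O[Si](CC)(CC)CC)=CC[C@H]2C(C)(C)CCC[C@]12C | intermediate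
19 | (1R,4aS,8aS)-1-[(3E)-5-{[tert-butyl(diphenyl)silyl]oxy}-3-methylpent-3-en-1-yl]-1-hydroxy-5,5,8a-trimethyloctahydronaphthalen-2(1H)-one | C/C(=C\CO[Si](c1ccccc1)(c1ccccc1)C(C)(C)C)CC[C@]1(O)C(=O)CC[C@H]2C(C)(C)CCC[C@]12C | intermediate
20 | (1R,4aS,8aS)-1-[(3E)-5-{[tert-butyl(diphenyl)silyl]oxy}-3-methylpent-3-en-1-yl]-5,5,8a-trimethyloctahydronaphthalen-2(1H)-one | C/C(=C\CO[Si](c1ccccc1)(c1ccccc1)C(C)(C)C)CC[C@H]1C(=O)CC[C@H]2C(C)(C)CCC[C@]12C | intermediate
21 | (1R,4aS,8aS)-1-[(3E)-5-{[tert-butyl(diphenyl)silyl]oxy}-3-methylpent-3-en-1-yl]-5,5,8a-trimethyl-1,4,4a,5,6,7,8,8a-octahydronaphthalen-2-yl trifluoromethanesulfonate | C/C(=C\CO[Si](c1ccccc1)(c1ccccc1)C(C)(C)C)CC[C@H]1C(OS(=O)(=O)C(F)(F)F)=CC[C@H]2C(C)(C)CCC[C@]12C | intermediate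
22 | (1R,4aS,8aS)-1-[(3E)-5-{[tert-butyl(diphenyl)silyl]oxy}-3-methylpent-3-en-1-yl]-5,5,8a-trimethyl-1,4,4a,5,6,7,8,8a-octahydronaphthalene-2-carboxylic acid | C/C(=C\CO[Si](c1ccccc1)(c1ccccc1)C(C)(C)C)CC[C@H]1C(C(=O)O)=CC[C@H]2C(C)(C)CCC[C@]12C | intermediate
23 | (1R,4aS,8aS)-1-[(3E)-5-hydroxy-3-methylpent-3-en-1-yl]-5,5,8a-trimethyl-1,4,4a,5,6,7,8,8a-octahydronaphthalene-2-carboxylic acid | C/C(=C\CO)CC[C@H]1C(C(=O)O)=CC[C@H]2C(C)(C)CCC[C@]12C | intermediate
24 | 2-methylpropanoic (1R,4aS,8aS)-5,5,8a-trimethyl-1-[(3E)-3-methyl-5-[(2-methylpropanoyl)oxy]pent-3-en-1-yl]-1,4,4a,5,6,7,8,8a-octahydronaphthalene-2-carboxylic anhydride | C/C(=C\COC(=O)C(C)C)CC[C@H]1C(C(=O)OC(=O)C(C)C)=CC[C@H]2C(C)(C)CCC[C@]12C | intermediate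
25 | (1R,4aS,8aS)-5,5,8a-trimethyl-1-[(3E)-3-methyl-5-[(2-methylpropanoyl)oxy]pent-3-en-1-yl]-1,4,4a,5,6,7,8,8a-octahydronaphthalene-2-carboxylic acid | C/C(=C\COC(=O)C(C)C)CC[C@H]1C(C(=O)O)=CC[C@H]2C(C)(C)CCC[C@]12C | target

**Step count**

Total steps: 15. Longest linear sequence: 12 steps (steps 1–6 and 10–15); the side-chain branch (steps 7–9) joins in step 10.

**Steps most likely to fail, with fallbacks**

Step 3 (key step). The naked enolate or the ylide may be quenched by proton transfer from the C8 methylene of product already formed, and O-alkylation or fluoride-promoted intermolecular aldol addition may consume material before ring closure. The fallback closes ring A by ring-closing metathesis instead and forms the two bonds in separate, known steps. It sets out from 4 and returns at 8. Wittig methylenation of the aldehyde (Ph3PCH3Br, KN(SiMe3)2, THF) should give trimethyl{[(3S)-2-methyl-3-(2-methylbut-3-en-2-yl)cyclohex-1-en-1-yl]oxy}silane F1. Regiospecific allylation of F1 (MeLi, THF, 0 °C; then allyl bromide, −78 °C → rt), anti to the C5 substituent, should give (2S,3S)-2-methyl-3-(2-methylbut-3-en-2-yl)-2-(prop-2-en-1-yl)cyclohexan-1-one F2. Ring-closing metathesis of F2 with the second-generation Grubbs catalyst (CH2Cl2, 40 °C) forms the C2=C3 bond and gives 8.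

Step 1. The α-methyl group of 1 may disturb binding to the catalyst, which would show as poor facial selectivity or slow turnover. The fallback uses the unsubstituted enone, for which this catalyst type has direct precedent, and brings in C20 afterwards. It sets out from 2 (with cyclohex-2-en-1-one in place of 1) and returns at 3. The same Mukaiyama–Michael conditions, run with the (R)-configured catalyst for this enone, should give methyl 2-methyl-2-[(1R)-3-[(trimethylsilyl)oxy]cyclohex-2-en-1-yl]propanoate F3. Aminomethylation with CH2=NMe2+ I− (CH2Cl2) should give the Mannich base methyl 2-[(1R,2R)-2-[(dimethylamino)methyl]-3-oxocyclohexyl]-2-methylpropanoate F4. Quaternization and elimination (MeI; then DBU) give methyl 2-methyl-2-[(1R)-2-methylidene-3-oxocyclohexyl]propanoate F5. Conjugate reduction of F5 with LiBH(s-Bu)3 (THF, −78 °C) and O-silylation of the enolate with Me3SiCl gives 3 with the enol double bond in the required position.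

Step 5. Under oxygen and strong base the 1,2-dione may be over-oxidized with C–C cleavage to a seco-diacid. The fallback oxidizes in two controlled stages. It sets out from 9 and returns at 10. Enolate hydroxylation (KN(SiMe3)2, THF, −78 °C; then 3-phenyl-2-(phenylsulfonyl)oxaziridine), from the face anti to the C10 methyl, should give (2R,4aS,8aS)-2-hydroxy-5,5,8a-trimethyloctahydronaphthalen-1(2H)-one F6. Swern oxidation of F6 (DMSO, (COCl)2, Et3N, CH2Cl2, −78 °C) gives the 1,2-dione, which enolizes to 10.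

**Further compounds**

F1 | step 3 | trimethyl{[(3S)-2-methyl-3-(2-methylbut-3-en-2-yl)cyclohex-1-en-1-yl]oxy}silane | C=CC(C)(C)[C@@H]1CCCC(O[Si](C)(C)C)=C1C
F2 | step 3 | (2S,3S)-2-methyl-3-(2-methylbut-3-en-2-yl)-2-(prop-2-en-1-yl)cyclohexan-1-one | C=CC(C)(C)[C@@H]1CCCC(=O)[C@@]1(C)CC=C
F3 | step 1 | methyl 2-methyl-2-[(1R)-3-[(trimethylsilyl)oxy]cyclohex-2-en-1-yl]propanoate | COC(=O)C(C)(C)[C@@H]1CCCC(O[Si](C)(C)C)=C1
F4 | step 1 | methyl 2-[(1R,2R)-2-[(dimethylamino)methyl]-3-oxocyclohexyl]-2-methylpropanoate | COC(=O)C(C)(C)[C@@H]1CCCC(=O)[C@H]1CN(C)C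
F5 | step 1 | methyl 2-methyl-2-[(1R)-2-methylidene-3-oxocyclohexyl]propanoate | COC(=O)C(C)(C)[C@@H]1CCCC(=O)C1=C
F6 | step 5 | (2R,4aS,8aS)-2-hydroxy-5,5,8a-trimethyloctahydronaphthalen-1(2H)-one | O=C1[C@H](O)CC[C@H]2C(C)(C)CCC[C@]12C
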